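**Retrosynthetic overview**
- The C15 ester is put on last by chemoselective acylation of the primary allylic alcohol of the macrocyclic 6,15-diol with (Z)-2-(acetoxymethyl)but-2-enoic acid (made from crotonaldehyde).
- The ten-membered ring is closed at C6–C7 by a chromium-catalysed intramolecular allylation of a (C4=C5)-enal with a 3-(bromomethyl)butenolide. This step also creates C6 and C7 and turns the butenolide into the trans-fused α-methylene lactone.
- Ring order: butenolide first (ring-closing metathesis of a 2-(bromomethyl)acrylate on the C8 carbinol), carbocycle second.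
- The open chain is joined at C1–C2 by a B-alkyl Suzuki–Miyaura coupling of a west (E)-vinyl iodide (C7–C10, C14, C1) with an east borane (C2–C6, C15).
- West piece from (S)-epichlorohydrin and ethynyltrimethylsilane (Zr-catalysed carboalumination); east piece from but-2-yne-1,4-diol (trans-hydroalumination/iodination, Suzuki vinylation).

Assumption: positions are given in germacrane numbering (ring C1–C10, C11–C13 lactone unit closed on O8, C14 methyl, C15 oxygenated methylene); the target is (6R,7S,8S).

**Route**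

Step 1
Reactants: 1 (S)-epichlorohydrin; 2 ethynyltrimethylsilane
Product: 4 (2S)-1-chloro-5-(trimethylsilyl)pent-4-yn-2-ol, via lithium trimethylsilylacetylide 3 (not isolated)
Conditions: n-BuLi, THF, −78 °C; BF3·OEt2, then 1, −78 °C; aq. NH4Cl
Reagents that add atoms: none
Why: BF3-promoted epoxide opening by the lithium acetylide at the unsubstituted carbon (Yamaguchi-type alkynylation) leaves the C–O stereocentre (future C8) untouched.

Step 2
Reactants: 4 (2S)-1-chloro-5-(trimethylsilyl)pent-4-yn-2-ol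
Product: 6 (3S)-6-(trimethylsilyl)hex-1-en-5-yn-3-ol, via (2S)-2-[3-(trimethylsilyl)prop-2-ynyl]oxirane 5 (not isolated)
Conditions: Me3S+ I− (3 equiv), n-BuLi (2.9 equiv), THF, −20 °C → rt; aq. NH4Cl
Reagents that add atoms: trimethylsulfonium iodide, C[S+](C)C.[I-]
Why: The chlorohydrin closes to the epoxide, which dimethylsulfonium methylide opens and then eliminates Me2S (one-carbon epoxide-to-allylic-alcohol homologation), so the carbinol configuration is retained.

Step 3
Reactants: 6 (3S)-6-(trimethylsilyl)hex-1-en-5-yn-3-ol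
Product: 7 (3S)-hex-1-en-5-yn-3-ol
Conditions: K2CO3 (0.2 equiv), MeOH, rt
Reagents that add atoms: none
Why: Base-catalysed methanolysis of the alkynyl C–Si bond (protodesilylation) frees the terminal alkyne without touching the stereocentre.

Step 4
Reactants: 7 (3S)-hex-1-en-5-yn-3-ol
Product: 9 (3S,5E)-6-iodo-5-methylhexa-1,5-dien-3-ol, via (5E)-alkenyldimethylalane dimethylaluminium alkoxide 8 (not isolated)
Conditions: AlMe3 (3 equiv), Cp2ZrCl2 (0.3 equiv), CH2Cl2, 0 °C → rt; [I][I] in THF, −30 °C; aq. sodium potassium tartrate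
Reagents that add atoms: trimethylaluminium, C[Al](C)C; iodine, [I][I]
Why: Zirconium-catalysed Negishi carboalumination adds Me and Al syn across the terminal alkyne (Me to the internal carbon) and iodinolysis proceeds with retention, which fixes the 1(10)E trisubstituted alkene.

Step 5
Reactants: 10 but-2-yne-1,4-diol
Product: 11 4-[(tert-butyldimethylsilyl)oxy]but-2-yn-1-ol
Conditions: 10 (3 equiv), TBSCl (1 equiv), imidazole, DMF, 0 °C → rt
Reagents that add atoms: tert-butyldimethylsilyl chloride, CC(C)(C)[Si](C)(C)Cl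
Why: Statistical monosilylation of the symmetrical diol used in excess gives the mono-ether; the unreacted diol is washed out with water.

Step 6
Reactants: 11 4-[(tert-butyldimethylsilyl)oxy]but-2-yn-1-ol
Product: 13 (2Z)-4-[(tert-butyldimethylsilyl)oxy]-3-iodobut-2-en-1-ol, via sodium cyclic alkenylalanate 12 (not isolated)
Conditions: NaAlH2(OCH2CH2OMe)2 (1.5 equiv), THF, 0 °C; EtOAc; [I][I], −78 °C → 0 °C
Reagents that add atoms: iodine, [I][I]
Why: Hydroxyl-directed trans-hydroalumination delivers Al to the distal alkyne carbon through a five-membered alanate, and iodinolysis with retention gives only the (Z)-γ-iodo allylic alcohol (I cis to CH2OH).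

Step 7
Reactants: 13 (2Z)-4-[(tert-butyldimethylsilyl)oxy]-3-iodobut-2-en-1-ol; 14 potassium vinyltrifluoroborate
Product: 15 (2E)-3-{[(tert-butyldimethylsilyl)oxy]methyl}penta-2,4-dien-1-ol
Conditions: PdCl2(dppf) (5 mol %), Cs2CO3 (3 equiv), THF/H2O 9:1, 65 °C
Reagents that add atoms: none
Why: Suzuki–Miyaura vinylation of the vinyl iodide with retention places the C2–C3 unit cis to the CH2OH carbon (C6), which is the C4=C5 geometry of the target.

Step 8
Reactants: 15 (2E)-3-{[(tert-butyldimethylsilyl)oxy]methyl}penta-2,4-dien-1-ol; 9 (3S,5E)-6-iodo-5-methylhexa-1,5-dien-3-ol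
Product: 17 (2E,6E,9S)-3-{[(tert-butyldimethylsilyl)oxy]methyl}-7-methylundeca-2,6,10-triene-1,9-diol, via B-alkyl-9-BBN borane 16 (not isolated)
Conditions: 15, 9-BBN (2.2 equiv), THF, 0 °C → rt; 3 M aq. Cs2CO3; 9 (0.9 equiv), PdCl2(dppf) (5 mol %), AsPh3 (10 mol %), DMF, rt
Reagents that add atoms: none
Why: 9-BBN hydroborates only the terminal CH2 of the diene (anti-Markovnikov), and the B-alkyl Suzuki–Miyaura coupling on zerovalent palladium joins C1–C2 with retention of both alkene geometries.

Step 9
Reactants: 17 (2E,6E,9S)-3-{[(tert-butyldimethylsilyl)oxy]methyl}-7-methylundeca-2,6,10-triene-1,9-diol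
Product: 18 (2E,6E,9S)-3-{[(tert-butyldimethylsilyl)oxy]methyl}-9-hydroxy-7-methylundeca-2,6,10-trienal
Conditions: TEMPO (10 mol %), PhI(OAc)2 (1.1 equiv), CH2Cl2, rt
Reagents that add atoms: none
Why: The oxoammonium oxidation is strongly selective for the primary allylic alcohol over the hindered secondary carbinol and is mild enough to keep the enal geometry (CHO cis to the C3 chain).

Step 10
Reactants: 18 (2E,6E,9S)-3-{[(tert-butyldimethylsilyl)oxy]methyl}-9-hydroxy-7-methylundeca-2,6,10-trienal; 19 2-(bromomethyl)prop-2-enoic acid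
Product: 20 (3S,5E,9E)-9-{[(tert-butyldimethylsilyl)oxy]methyl}-5-methyl-11-oxoundeca-1,5,9-trien-3-yl 2-(bromomethyl)prop-2-enoate
Conditions: DCC (1.3 equiv), DMAP (5 mol %), CH2Cl2, 0 °C
Reagents that add atoms: none
Why: Steglich esterification acylates the C8 hydroxyl without breaking its C–O bond, so the (S) centre is retained.

Step 11
Reactants: 20 (3S,5E,9E)-9-{[(tert-butyldimethylsilyl)oxy]methyl}-5-methyl-11-oxoundeca-1,5,9-trien-3-yl 2-(bromomethyl)prop-2-enoate
Product: 21 (2E,6E)-8-[(2S)-4-(bromomethyl)-5-oxo-2,5-dihydrofuran-2-yl]-3-{[(tert-butyldimethylsilyl)oxy]methyl}-7-methylocta-2,6-dienal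
Conditions: second-generation Grubbs catalyst RuCl2(=CHPh)(PCy3)(H2IMes) (5 mol %), CH2Cl2 (5 mM), 40 °C
Reagents that add atoms: none
Why: Ring-closing metathesis between the monosubstituted vinyl group and the 1,1-disubstituted acrylate closes the five-membered butenolide; the trisubstituted alkenes and the enal are poor metathesis partners.

Step 12
Reactants: 21 (2E,6E)-8-[(2S)-4-(bromomethyl)-5-oxo-2,5-dihydrofuran-2-yl]-3-{[(tert-butyldimethylsilyl)oxy]methyl}-7-methylocta-2,6-dienal
Product: 24 (6R,7S,8S)-15-[(tert-butyldimethylsilyl)oxy]-6-hydroxygermacra-1(10),4,11(13)-trien-12,8-olide, via allylchromium dichloride 22 (not isolated), via C6 trimethylsilyl ether 23 (not isolated)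
Conditions: CrCl2 (15 mol %), Mn powder (3 equiv), TMSCl (2.5 equiv), THF, rt, 21 added by syringe pump over 12 h (2 mM final); then 10 % aq. citric acid
Reagents that add atoms: none
Why: Proposed new method: a Nozaki–Hiyama–Kishi macrocyclisation that is catalytic in chromium and uses a 3-(bromomethyl)butenolide as the allyl donor; divalent chromium (regenerated by Mn) reduces the C–Br bond to the trivalent allylchromium 22, which adds through its ring γ-carbon (C7) to the tethered enal in a six-membered chair transition state, the C8 side chain shielding one lactone face so that C6 enters trans to C9 (7S) and the ring-locked E-type allyl geometry with C5 equatorial giving the anti carbinol (6R), while TMSCl silylates the chromium alkoxide to release the metal for turnover; the closest known reactions are chromium-catalysed 2-(alkoxycarbonyl)allylation of aldehydes to α-methylene-γ-butyrolactones, stoichiometric CrCl2 cyclisations of ω-formyl allylic bromides to germacrane rings, and zinc or indium Barbier additions of 3-(bromomethyl)furan-2(5H)-ones.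

Step 13
Reactants: 24 (6R,7S,8S)-15-[(tert-butyldimethylsilyl)oxy]-6-hydroxygermacra-1(10),4,11(13)-trien-12,8-olide
Product: 25 (6R,7S,8S)-6,15-dihydroxygermacra-1(10),4,11(13)-trien-12,8-olide
Conditions: HF·pyridine, pyridine, THF, 0 °C → rt
Reagents that add atoms: none
Why: Buffered fluoride desilylation removes the primary silyl ether without base, so the α-methylene lactone and the stereocentres are not disturbed.

Step 14
Reactants: 26 (E)-but-2-enal
Product: 27 (2Z)-2-iodobut-2-enal
Conditions: [I][I] (1.5 equiv), K2CO3 (1.2 equiv), DMAP (20 mol %), THF/H2O 1:1, rt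
Reagents that add atoms: iodine, [I][I]
Why: Amine-catalysed α-iodination (conjugate addition of DMAP, iodination of the enolate, elimination) gives the thermodynamic (Z)-iodoenal with CH3 trans to CHO.

Step 15
Reactants: 27 (2Z)-2-iodobut-2-enal
Product: 28 (2Z)-2-iodobut-2-en-1-ol
Conditions: NaBH4, CeCl3·7H2O, MeOH, 0 °C
Reagents that add atoms: none
Why: Luche 1,2-reduction gives the allylic alcohol with the alkene geometry unchanged.

Step 16
Reactants: 28 (2Z)-2-iodobut-2-en-1-ol
Product: 30 (2Z)-2-(hydroxymethyl)but-2-enoic acid, via dilithio vinyllithium alkoxide 29 (not isolated)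
Conditions: n-BuLi (1.05 equiv), then t-BuLi (2.1 equiv), Et2O, −78 °C; CO2; 1 M HCl
Reagents that add atoms: carbon dioxide, O=C=O
Why: Iodine–lithium exchange on the lithium alkoxide and carboxylation of the configurationally stable vinyllithium occur with retention, so CO2H ends cis to CH3 (angelate-type Z geometry).

Step 17
Reactants: 30 (2Z)-2-(hydroxymethyl)but-2-enoic acid
Product: 31 (2Z)-2-(acetoxymethyl)but-2-enoic acid
Conditions: Ac2O (1.5 equiv), pyridine, CH2Cl2, 0 °C → rt; H2O
Reagents that add atoms: acetic anhydride, CC(=O)OC(C)=O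
Why: O-Acetylation of the primary alcohol; any mixed anhydride at the acid is hydrolysed on aqueous work-up.

Step 18
Reactants: 31 (2Z)-2-(acetoxymethyl)but-2-enoic acid; 25 (6R,7S,8S)-6,15-dihydroxygermacra-1(10),4,11(13)-trien-12,8-olide
Product: 33 CNP0184624.2, via (2Z)-2-(acetoxymethyl)but-2-enoyl chloride 32 (not isolated)
Conditions: 31 (1.05 equiv), 1-chloro-N,N,2-trimethylprop-1-en-1-amine, CH2Cl2, 0 °C; then 25, 2,4,6-collidine, CH2Cl2, −40 °C → 0 °C
Reagents that add atoms: none
Why: The acid chloride, made under neutral conditions, acylates the unhindered primary allylic C15 hydroxyl in preference to the hindered secondary C6 hydroxyl (chemoselective acylation), and the absence of nucleophilic catalysts avoids Z→E isomerisation of the enoate.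

**Compound list**
1 | (S)-epichlorohydrin, (2S)-2-(chloromethyl)oxirane | ClC[C@@H]1CO1 | starting material
2 | ethynyltrimethylsilane | C#C[Si](C)(C)C | starting material
3 | lithium trimethylsilylacetylide | [Li]C#C[Si](C)(C)C | intermediate
4 | (2S)-1-chloro-5-(trimethylsilyl)pent-4-yn-2-ol | ClC[C@@H](O)CC#C[Si](C)(C)C | intermediate
5 | (2S)-2-[3-(trimethylsilyl)prop-2-ynyl]oxirane | C1[C@@H](O1)CC#C[Si](C)(C)C | intermediate
6 | (3S)-6-(trimethylsilyl)hex-1-en-5-yn-3-ol | C=C[C@@H](O)CC#C[Si](C)(C)C | intermediate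
7 | (3S)-hex-1-en-5-yn-3-ol | C=C[C@@H](O)CC#C | intermediate
8 | (5E)-alkenyldimethylalane of 7 as its dimethylaluminium alkoxide (Al on the terminal alkene carbon, trans to C9) | C=C[C@@H](O[Al](C)C)C/C(C)=C/[Al](C)C | intermediate
9 | (3S,5E)-6-iodo-5-methylhexa-1,5-dien-3-ol | C=C[C@@H](O)C/C(C)=C/I | intermediate
10 | but-2-yne-1,4-diol | OCC#CCO | starting material
11 | 4-[(tert-butyldimethylsilyl)oxy]but-2-yn-1-ol | OCC#CCO[Si](C)(C)C(C)(C)C | intermediate
12 | sodium cyclic alkenylalanate from trans-hydroalumination of 11 (five-membered O–Al–C ring, Al on the carbon bearing CH2OTBS) | [Na+].COCCO[Al-]1(OCCOC)OCC=C1CO[Si](C)(C)C(C)(C)C | intermediate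
13 | (2Z)-4-[(tert-butyldimethylsilyl)oxy]-3-iodobut-2-en-1-ol | OC/C=C(\I)CO[Si](C)(C)C(C)(C)C | intermediate
14 | potassium vinyltrifluoroborate | C=C[B-](F)(F)F.[K+] | starting material
15 | (2E)-3-{[(tert-butyldimethylsilyl)oxy]methyl}penta-2,4-dien-1-ol (vinyl cis to CH2OH) | OC/C=C(\C=C)CO[Si](C)(C)C(C)(C)C | intermediate
16 | (2E)-5-(9-borabicyclo[3.3.1]nonan-9-yl)-3-{[(tert-butyldimethylsilyl)oxy]methyl}pent-2-en-1-ol (drawn as the free alcohol) | OC/C=C(\CCB1C2CCCC1CCC2)CO[Si](C)(C)C(C)(C)C | intermediate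
17 | (2E,6E,9S)-3-{[(tert-butyldimethylsilyl)oxy]methyl}-7-methylundeca-2,6,10-triene-1,9-diol | C=C[C@@H](O)C/C(C)=C/CC/C(CO[Si](C)(C)C(C)(C)C)=C\CO | intermediate
18 | (2E,6E,9S)-3-{[(tert-butyldimethylsilyl)oxy]methyl}-9-hydroxy-7-methylundeca-2,6,10-trienal | C=C[C@@H](O)C/C(C)=C/CC/C(CO[Si](C)(C)C(C)(C)C)=C\C=O | intermediate
19 | 2-(bromomethyl)prop-2-enoic acid | C=C(CBr)C(=O)O | starting material
20 | (3S,5E,9E)-9-{[(tert-butyldimethylsilyl)oxy]methyl}-5-methyl-11-oxoundeca-1,5,9-trien-3-yl 2-(bromomethyl)prop-2-enoate | C=C[C@@H](OC(=O)C(=C)CBr)C/C(C)=C/CC/C(CO[Si](C)(C)C(C)(C)C)=C\C=O | intermediate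
21 | (2E,6E)-8-[(2S)-4-(bromomethyl)-5-oxo-2,5-dihydrofuran-2-yl]-3-{[(tert-butyldimethylsilyl)oxy]methyl}-7-methylocta-2,6-dienal | BrCC1=C[C@H](C/C(C)=C/CC/C(CO[Si](C)(C)C(C)(C)C)=C\C=O)OC1=O | intermediate
22 | trivalent allylchromium dichloride of 21 (CrCl2 on the exocyclic CH2 of the butenolide; solvent ligands omitted) | Cl[Cr](Cl)CC1=C[C@H](C/C(C)=C/CC/C(CO[Si](C)(C)C(C)(C)C)=C\C=O)OC1=O | intermediate
23 | C6 trimethylsilyl ether of 24 | C=C1C(=O)O[C@H]2C/C(C)=C/CC/C(CO[Si](C)(C)C(C)(C)C)=C\[C@@H](O[Si](C)(C)C)[C@H]12 | intermediate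
24 | (6R,7S,8S)-15-[(tert-butyldimethylsilyl)oxy]-6-hydroxygermacra-1(10),4,11(13)-trien-12,8-olide (1(10)E; C3 and C6 cis on C4=C5; trans-fused lactone) | C=C1C(=O)O[C@H]2C/C(C)=C/CC/C(CO[Si](C)(C)C(C)(C)C)=C\[C@@H](O)[C@H]12 | intermediate
25 | (6R,7S,8S)-6,15-dihydroxygermacra-1(10),4,11(13)-trien-12,8-olide | C=C1C(=O)O[C@H]2C/C(C)=C/CC/C(CO)=C\[C@@H](O)[C@H]12 | intermediate
26 | (E)-but-2-enal (crotonaldehyde) | C/C=C/C=O | starting material
27 | (2Z)-2-iodobut-2-enal | C/C=C(\I)C=O | intermediate
28 | (2Z)-2-iodobut-2-en-1-ol | C/C=C(\I)CO | intermediate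
29 | O,C-dilithio derivative of 28 (vinyllithium alkoxide, geometry retained) | C/C=C(\[Li])CO[Li] | intermediate
30 | (2Z)-2-(hydroxymethyl)but-2-enoic acid | C/C=C(\C(=O)O)CO | intermediate
31 | (2Z)-2-(acetoxymethyl)but-2-enoic acid | C/C=C(\C(=O)O)COC(C)=O | intermediate
32 | (2Z)-2-(acetoxymethyl)but-2-enoyl chloride | C/C=C(\C(Cl)=O)COC(C)=O | intermediate
33 | CNP0184624.2, (6R,7S,8S)-15-{[(2Z)-2-(acetoxymethyl)but-2-enoyl]oxy}-6-hydroxygermacra-1(10),4,11(13)-trien-12,8-olide | C=C1C(=O)O[C@H]2C/C(C)=C/CC/C(COC(=O)/C(=C\C)COC(C)=O)=C\[C@@H](O)[C@H]12 | target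

**Step count and risks**

Total steps: 18. Longest linear sequence: 11 steps (1–4, 8–13, 18), which is 61 % of the total. The east branch (5–7) and the side-chain branch (14–17) run in parallel.

The three steps most likely to fail:

Step 12 (the new macrocyclisation). The risks are oligomerisation, chromium-catalysed pinacol coupling of the enal, and a facial course other than the predicted trans/anti one. The fallback uses known reactions only and reverses the order of the two fragment unions; it sets out from 9 and 15 and returns at 24. Acylate 9 with 19 (DCC, cat. DMAP) to (3S,5E)-6-iodo-5-methylhexa-1,5-dien-3-yl 2-(bromomethyl)prop-2-enoate F1. Close the butenolide by ring-closing metathesis (second-generation Grubbs catalyst RuCl2(=CHPh)(PCy3)(H2IMes)) to (5S)-3-(bromomethyl)-5-[(2E)-3-iodo-2-methylprop-2-enyl]furan-2(5H)-one F2. Oxidise 15 with MnO2 to (2E)-3-{[(tert-butyldimethylsilyl)oxy]methyl}penta-2,4-dienal F3, used at once. Join F2 and F3 by an intermolecular indium-mediated Barbier allylation (In powder, THF/H2O), the established way from 3-(bromomethyl)butenolides to β-(hydroxyalkyl)-α-methylene-γ-butyrolactones, to give the open-chain trans-lactone carbinol F4. Hydroborate the terminal vinyl group of F4 with 9-BBN to the alkylborane F5 and close the ring at C1–C2 by an intramolecular B-alkyl Suzuki–Miyaura coupling (PdCl2(dppf), AsPh3, Cs2CO3, DMF/THF/H2O, high dilution) to reach 24.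

Step 9 (early enal). The risks are incomplete selectivity between the two allylic alcohols and isomerisation of the enal (CHO cis to the C3 chain) while it is carried through steps 10 and 11. The fallback differentiates the alcohols by protection and moves the oxidation to just before the ring closure; it sets out from 17 and returns at 21. Silylate the primary hydroxyl selectively (TESCl, imidazole, CH2Cl2, −78 °C) to the C6 triethylsilyl ether of 17 F6. Esterify with 19 (DCC, cat. DMAP) to the 2-(bromomethyl)acrylate F7. Ring-closing metathesis gives the butenolide triethylsilyl ether F8. AcOH/THF/H2O removes the triethylsilyl group only, giving the butenolide allylic alcohol F9, and MnO2 oxidation gives 21.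

Step 18 (final acylation). The risks are acylation of the C6 hydroxyl as well and loss of the Z geometry of the side chain. The fallback replaces chemoselectivity by orthogonal protection; it sets out from 24 and returns at 33. Silylate the C6 hydroxyl (TBSOTf, 2,6-lutidine) to the 6,15-bis(tert-butyldimethylsilyl) ether F10. HF·pyridine/pyridine in THF at 0 °C cleaves only the primary allylic silyl ether, giving the 6-O-silyl C15 alcohol F11. Acylate with acid chloride 32 (pyridine, CH2Cl2, 0 °C) to the 6-O-silyl ester F12, and remove the secondary silyl ether with HF·pyridine in MeCN at rt to give 33.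

**Further compounds**
F1 | step 12 | (3S,5E)-6-iodo-5-methylhexa-1,5-dien-3-yl 2-(bromomethyl)prop-2-enoate | C=C[C@@H](OC(=O)C(=C)CBr)C/C(C)=C/I
F2 | step 12 | (5S)-3-(bromomethyl)-5-[(2E)-3-iodo-2-methylprop-2-enyl]furan-2(5H)-one | BrCC1=C[C@H](C/C(C)=C/I)OC1=O
F3 | step 12 | (2E)-3-{[(tert-butyldimethylsilyl)oxy]methyl}penta-2,4-dienal | O=C/C=C(\C=C)CO[Si](C)(C)C(C)(C)C
F4 | step 12 | open-chain Barbier adduct: trans-fused α-methylene lactone with the C8 iodoalkenyl chain and the C6 dienyl carbinol | C=C1C(=O)O[C@@H](C/C(C)=C/I)[C@@H]1[C@H](O)/C=C(\C=C)CO[Si](C)(C)C(C)(C)C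
F5 | step 12 | B-alkyl-9-BBN borane of F4 | C=C1C(=O)O[C@@H](C/C(C)=C/I)[C@@H]1[C@H](O)/C=C(\CCB3C4CCCC3CCC4)CO[Si](C)(C)C(C)(C)C
F6 | step 9 | C6 triethylsilyl ether of 17 | C=C[C@@H](O)C/C(C)=C/CC/C(CO[Si](C)(C)C(C)(C)C)=C\CO[Si](CC)(CC)CC
F7 | step 9 | 2-(bromomethyl)prop-2-enoate of F6 | C=C[C@@H](OC(=O)C(=C)CBr)C/C(C)=C/CC/C(CO[Si](C)(C)C(C)(C)C)=C\CO[Si](CC)(CC)CC
F8 | step 9 | 3-(bromomethyl)butenolide with the C6 triethylsilyl ether | BrCC1=C[C@H](C/C(C)=C/CC/C(CO[Si](C)(C)C(C)(C)C)=C\CO[Si](CC)(CC)CC)OC1=O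
F9 | step 9 | 3-(bromomethyl)butenolide with the free C6 allylic alcohol | BrCC1=C[C@H](C/C(C)=C/CC/C(CO[Si](C)(C)C(C)(C)C)=C\CO)OC1=O
F10 | step 18 | 6,15-bis(tert-butyldimethylsilyl) ether of 25 | C=C1C(=O)O[C@H]2C/C(C)=C/CC/C(CO[Si](C)(C)C(C)(C)C)=C\[C@@H](O[Si](C)(C)C(C)(C)C)[C@H]12
F11 | step 18 | 6-O-(tert-butyldimethylsilyl) ether of 25 with free C15 hydroxyl | C=C1C(=O)O[C@H]2C/C(C)=C/CC/C(CO)=C\[C@@H](O[Si](C)(C)C(C)(C)C)[C@H]12
F12 | step 18 | 6-O-(tert-butyldimethylsilyl) ether of 33 | C=C1C(=O)O[C@H]2C/C(C)=C/CC/C(COC(=O)/C(=C\C)COC(C)=O)=C\[C@@H](O[Si](C)(C)C(C)(C)C)[C@H]12
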